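## The problem

Compound 21 is (−)-quinic acid with a galloyl ester on each of its three secondary hydroxyls: a single cyclohexane ring in which C1 carries OH and CO2H, C2 and C6 are methylenes and C3, C4 and C5 carry the aroyloxy groups, with no ring fusion to relay stereochemistry. The C4 oxygen is cis to the C3 oxygen and to the C1 hydroxyl and trans to the C5 oxygen (C3 and C5 both R), so that in the chair the C3 oxygen is axial while the C4 and C5 oxygens and the carboxyl group are equatorial. C1 is quaternary and is stereogenic only because its two ring arms differ, so it can be fixed first in an acyclic precursor and used to steer C4 and C5, while C3 can be set last from its neighbours. The nine phenolic hydroxyls are oxidation-prone and must stay masked to the end, and once the three aryl esters are in place hydroxide and alkoxide are excluded. A C3 ketone flanked by β-oxygens at C1 and C5 eliminates readily under base, which limits what may be done at that oxidation level. The enabling feature is the C3–C4–C5 triad: with C3 as a ketone it is an α,β-dihydroxy ketone, the aldol of a hydroxymethyl ketone (C2–C3(=O)–C4H2OH) with an aldehyde at C5. Because both partners hang from C1, forming the C4–C5 bond closes the ring and creates the trans-diol in one event.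

## Retrosynthesis

**21 ⇒ 20 ⇒ 19.** The last bonds made are nine phenolic O–H bonds, by hydrogenolysis of the benzyl ethers of 20, which leaves esters alone. Before that, the two acetal C–O bonds of the pivalaldehyde acylal of 19 are cut by aqueous acid. Keeping C1–OH and CO2H locked in this acylal as far as 19 means the tertiary hydroxyl cannot be acylated and the carboxyl group needs no ester of its own; a separate ester and a free tertiary alcohol would add steps and a fourth acylation site. The forward step needs an acid that opens the acylal yet spares three aryl esters and nine aryl benzyl ethers.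

**19 ⇒ 18 ⇒ 17 ⇒ 14 + 16.** The three ester C–O bonds are cut one after another, each back to acid chloride 16, which comes in one step from commercial acid 15. All three secondary hydroxyls receive the same group, so no protecting group is needed. The esterification is staged, one equivalent at a time, in the expected order of accessibility: the equatorial C5 hydroxyl, then the axial C3 hydroxyl, then the C4 hydroxyl flanked on both sides. This keeps the heavy acyl donor near stoichiometry and lets the slow last acylation be driven on a defined diester 18. Every regioisomeric mono- or diester converges on the same triester 19, so an imperfect order costs nothing. The precursor 14 is the pivalaldehyde acetal of quinic acid, a C12 triol against C96 for 19.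

**14 ⇒ 13.** The C3–H bond is cut, taking the C3 carbinol back to a ketone. This is the change that turns C3–C4–C5 into an aldol retron; keeping C3 as a protected carbinol through ring closure would demand a glycolaldehyde-type nucleophile instead. The forward reduction must deliver hydride on the face cis to the C5 oxygen, which the free C5 hydroxyl of 13 can do by internal delivery.

**13 ⇒ 12.** The C4–C5 bond is cut. It is the only ring bond lying between two oxygenated carbons next to a carbonyl, so its retron is a hydroxy-ketone aldol. A C3–C4 cut would need acyl-anion chemistry and leave the diol to be made separately, and cuts at C1 would create the quaternary centre during ring closure. Precursor 12 is acyclic in its arms and has one carbon stereocentre besides the acetal carbon. The forward reaction must give the trans-diol with the C4 oxygen cis to the C1 oxygen.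

**12 ⇒ 10 ⇒ 8 ⇒ 6.** The aldehyde C=O is traced to the alkene of 10 (ozonolysis), so the sensitive keto aldehyde is released last under neutral conditions. The ketol arm is traced through diazo ketone 8 to the carboxymethyl arm of acid 6: the C3–C4 bond comes from acylation of a diazoalkane by chloride 7, and the C4–O bond from acidolysis of 8. The neighbouring plan, ketol from the allyl group and aldehyde from the acid, is rejected because it must tell two primary alcohols apart and passes through a γ-hydroxy dioxolanone that can lactonise. The chosen assignment makes the carboxymethyl arm C2–C3–C4 and the allyl group C6–C5, which fixes the enantiomer of 1.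

**6 ⇒ 3 + 4 ⇒ 1 + 2.** The C1–C6 bond is cut to allyl bromide 4 and the enolate of dioxolanone 3, which comes from malic acid 1 and pivalaldehyde 2. The electrophile enters anti to the tert-butyl group of the cis acetal, in the place of the former hydrogen. With the allyl group as the C6–C5 arm, the C1 configuration of 21 therefore requires (R)-malic acid. Both 1 and 2 are commercial, and the forward alkylation only needs the usual anti selectivity of this enolate class.

## Roads not taken

Alternative 1: Ireland–Claisen ring contraction. The cut is C1–C6. Forward, δ-lactone A1 (3-benzyloxy, 5-silyloxy, 6-vinyl, silyloxy and vinyl cis) is enolised and O-silylated; the [3,3] shift, forced through a boat by the ring, forms C1–C6, breaks the lactone C–O bond and gives cyclohexene acid A2.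
- Merits: C1 is set relative to C3 by chirality transfer from the vinyl-bearing carbon and the carboxyl group is already in place. This relay is at least as trustworthy as the enolate alkylation that gives 6, and more so than the catalyst-controlled closure of 12 to 13.
- Weak points: A2 carries only one of the three carbinol oxygens. C4 and C5 must be oxygenated from the alkene with C4–O cis and C5–O trans to the C3 oxygen, which syn-dihydroxylation cannot give. The silyl group must come off, and an epoxidation on the face of the C3 oxygen and a regioselective trans-diaxial opening at C5 are needed. A1 itself must first be built with two relevant stereocentres.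
- Comparison: in security of C1 this road equals or beats the chosen plan. Against that, the chosen plan installs both C4 and C5 oxygens in the ring-closing step, needs no hydroxyl protecting groups before the gallates, and reaches the ring in six steps from 1.

Alternative 2: two-directional alkylation of a dithiane. The cuts are C1–C2 and C1–C6. Forward, the anion of A4 (1,3-dithiane) is alkylated at both ends of the pool-derived (2S,4S)-diiodide A3, closing spiro dithioacetal A5.
- Merits: C3, C4 and C5 arrive with their oxygens from the chiral pool, and because A3 is C2-symmetric the middle carbon needs no control. On these three centres this road is clearly safer than an aldol followed by a ketone reduction.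
- Weak points: both alkylations are SN2 reactions at primary carbons flanked by β-alkoxy groups, so they are slow and open to E2 with a basic carbanion. More seriously, A5 delivers C1 only as a masked carbonyl. The carboxyl carbon and the tertiary hydroxyl must then be added by a cyanohydrin-type addition whose two faces differ only through the remote C4 substituent. A nitrile hydrolysis and an exchange of three acetal protecting groups for gallates follow.
- Comparison: the stereochemical risk moves from C4/C5 to C1. The chosen plan fixes C1 first by a reliable alkylation and carries the carboxyl carbon from step 1, at the price of an aldol whose facial control is less certain than pool-derived centres.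

Alternative 3: double Henry annulation with nitromethane as C6. The cuts are C5–C6 and C1–C6. Forward, A7 (nitromethane) adds to the aldehyde of keto ester A6 and, after a second deprotonation, to its ketone carbonyl, giving nitrocyclohexane A8.
- Merits: two C–C bonds and the ring form in one operation, C3 and C4 come from the pool as a cis-acetonide, and the benzyl ester would fall in the final hydrogenolysis. In bonds formed per step this outdoes the chosen plan.
- Weak points: three stereocentres (C5, C6, C1) arise in reversible additions, so the outcome at C1 and C5 is whatever the equilibrium prefers. The nitro group has no place in 21, and its reductive removal from a β,β'-dihydroxy nitroalkane competes with retro-Henry cleavage and dehydration. The acetonide must still be traded for gallates.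
- Comparison: the chosen plan forms one bond instead of two, but leaves nothing to erase, has C1 fixed beforehand, and maps the aldol oxidation pattern directly onto the target.

Key step: step 6

## Route

Remark on the chemistry: ethereal diazomethane is taken as a stock reagent, generated from commercial N-methyl-N-nitroso-p-toluenesulfonamide, and is not counted as a step. Ring positions are numbered as in quinic acid throughout.

Step 1
Reactants: 1 (R)-malic acid; 2 pivalaldehyde
Product: 3 2-[(2R,4R)-2-tert-butyl-5-oxo-1,3-dioxolan-4-yl]acetic acid (tert-butyl and carboxymethyl cis)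
Conditions: TsOH·H2O (cat.), H2SO4 (cat.), pentane, reflux, Dean–Stark; recrystallisation
Reagents that add atoms: none
Why: Acid-catalysed acetalisation of an α-hydroxy acid with pivalaldehyde (first stage of self-regeneration of stereocentres); the five-membered dioxolanone forms in preference to the six-membered ring through the β-carboxyl, and the cis isomer is favoured at equilibrium and purified by crystallisation, so the acetal carbon is R while the malic stereocentre is untouched.

Step 2
Reactants: 3 2-[(2R,4R)-2-tert-butyl-5-oxo-1,3-dioxolan-4-yl]acetic acid; 4 allyl bromide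
Product: 6 2-[(2R,4R)-2-tert-butyl-5-oxo-4-(prop-2-en-1-yl)-1,3-dioxolan-4-yl]acetic acid, via dilithium enolate carboxylate 5 (not isolated)
Conditions: LiN(SiMe3)2 (2.2 equiv), THF, −78 °C; then 4, −78 → −20 °C; cold aq. HCl quench
Reagents that add atoms: none
Why: Alkylation of a dioxolanone enolate (self-regeneration of stereocentres): two equivalents of base give the carboxylate and the ring enolate, the tert-butyl group shields its own face, and allyl bromide enters anti to it in the place of the former hydrogen, so the carboxymethyl arm stays cis to tert-butyl and the new quaternary centre is R.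

Step 3
Reactants: 6 2-[(2R,4R)-2-tert-butyl-5-oxo-4-(prop-2-en-1-yl)-1,3-dioxolan-4-yl]acetic acid
Product: 8 (2R,5R)-2-tert-butyl-5-(3-diazo-2-oxopropyl)-5-(prop-2-en-1-yl)-1,3-dioxolan-4-one, via acid chloride 7 (not isolated)
Conditions: (COCl)2, DMF (cat.), CH2Cl2, 0 °C → rt, evaporate; then CH2N2 (3 equiv), Et2O, 0 °C
Reagents that add atoms: diazomethane, C=[N+]=[N-]
Why: Acyl chloride formation under Vilsmeier catalysis, then acylation of diazomethane (first stage of the Arndt–Eistert sequence); a second equivalent of diazomethane takes up the HCl so that no chloromethyl ketone forms, and lactone, acetal and alkene are inert to both reagents, so no stereocentre is touched.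

Step 4
Reactants: 8 (2R,5R)-2-tert-butyl-5-(3-diazo-2-oxopropyl)-5-(prop-2-en-1-yl)-1,3-dioxolan-4-one
Product: 10 (2R,5R)-2-tert-butyl-5-(3-hydroxy-2-oxopropyl)-5-(prop-2-en-1-yl)-1,3-dioxolan-4-one, via trifluoroacetate ester 9 (not isolated)
Conditions: CF3CO2H, CH2Cl2, 0 °C; then sat. aq. NaHCO3, THF, 0 °C → rt
Reagents that add atoms: trifluoroacetic acid, OC(=O)C(F)(F)F
Why: Acidolysis of an α-diazo ketone: C-protonation gives the diazonium ion, trifluoroacetate displaces N2 at the primary carbon, and the very labile trifluoroacetate is then cleaved by bicarbonate, so the hydroxyl oxygen comes from the acid; the medium is anhydrous while acidic, which spares the acylal, and no metal carbene is involved, so the allyl group is not cyclopropanated.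

Step 5
Reactants: 10 (2R,5R)-2-tert-butyl-5-(3-hydroxy-2-oxopropyl)-5-(prop-2-en-1-yl)-1,3-dioxolan-4-one
Product: 12 (2R,5R)-2-tert-butyl-5-(3-hydroxy-2-oxopropyl)-5-(2-oxoethyl)-1,3-dioxolan-4-one, via secondary ozonide 11 (not isolated)
Conditions: O3, CH2Cl2, −78 °C; then PPh3, −78 °C → rt
Reagents that add atoms: ozone, [O-][O+]=O
Why: Criegee ozonolysis with reductive work-up turns the allyl group into the 2-oxoethyl arm under neutral conditions; the alkene is the only ozone-reactive site, the sensitive keto aldehyde is released last, and any cyclic hemiacetal form of 12 is in equilibrium with the open form.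

Step 6
Reactants: 12 (2R,5R)-2-tert-butyl-5-(3-hydroxy-2-oxopropyl)-5-(2-oxoethyl)-1,3-dioxolan-4-one
Product: 13 (2R,5R,8S,9R)-2-tert-butyl-8,9-dihydroxy-1,3-dioxaspiro[4.5]decane-4,7-dione (pivalaldehyde acetal of 3-dehydroquinic acid)
Conditions: L-proline (30 mol %), DMSO (0.05 M), rt
Reagents that add atoms: none
Why: L-Proline condenses with the C3 ketone and, as with hydroxyacetone donors, forms the enamine on the hydroxylated side; its carbon C4 adds to the aldehyde carbon C5, whose oxygen is hydrogen-bonded to the carboxylic acid of the catalyst, and hydrolysis of the iminium ion returns the catalyst. The closest known reactions are the Hajos–Parrish–Eder–Sauer–Wiechert cyclisation (proline, 6-enolendo) and the proline aldol of hydroxyacetone with aldehydes. The cyclohexane ring closes 6-(enolendo)-exo-trig, and since the enamine toward C2 or the enamine of the aldehyde could only close four-membered rings, one cyclisation is open. C4 is set by the catalyst: the (E)-enamine (OH anti to N) is attacked on the face that gives S at the hydroxylated carbon in intermolecular hydroxyacetone aldols. C5 is set by the tether: C6 must sit gauche to C3 about the forming bond while the aldehyde oxygen points to the acid, which places that oxygen anti to the C4 hydroxyl and gives the trans-diol with 5R (same donor face, opposite aldehyde face to the intermolecular case). In this closing chair both new oxygens and the C1 acyl carbon are axial; after bond formation the ring inverts to the chair with the C4 and C5 hydroxyls and the acyl carbon equatorial, which should also be the thermodynamically preferred diastereomer if the aldol equilibrates. The step needs diastereoselection against the existing C1 centre, where catalyst control has to outweigh the cost of the axial acyl carbon, and chemoselection against intermolecular aldol and β-elimination of the C1 oxygen, which high dilution, room temperature and the weakly basic zwitterionic catalyst favour.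

Step 7
Reactants: 13 (2R,5R,8S,9R)-2-tert-butyl-8,9-dihydroxy-1,3-dioxaspiro[4.5]decane-4,7-dione
Product: 14 (2R)-2-tert-butyl-7,8,9-trihydroxy-1,3-dioxaspiro[4.5]decan-4-one of quinic acid configuration (pivalaldehyde acetal of (−)-quinic acid across 1-OH and CO2H)
Conditions: Me4NBH(OAc)3 (5 equiv), MeCN/AcOH (1:1), −30 → −20 °C; aq. sodium potassium tartrate
Reagents that add atoms: none
Why: Hydroxyl-directed reduction with triacetoxyborohydride (Evans–Saksena reduction): the C5 hydroxyl exchanges an acetate on boron and delivers hydride through a six-membered chair to the face of C3 cis to the C5 oxygen, giving the 3,5-anti diol, that is the C3 hydroxyl cis to C4–OH and axial (3R); the reagent does not reduce the lactone and keeps the medium acidic, so neither acyl transfer nor β-elimination is triggered.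

Step 8
Reactants: 15 3,4,5-tris(benzyloxy)benzoic acid
Product: 16 3,4,5-tris(benzyloxy)benzoyl chloride
Conditions: (COCl)2, DMF (cat.), CH2Cl2, 0 °C → rt
Reagents that add atoms: oxalyl chloride, ClC(=O)C(=O)Cl
Why: Standard conversion of an aromatic acid into its chloride with oxalyl chloride under Vilsmeier catalysis; the benzyl ethers are inert.

Step 9
Reactants: 14 pivalaldehyde acetal of (−)-quinic acid; 16 3,4,5-tris(benzyloxy)benzoyl chloride
Product: 17 pivalaldehyde acetal (R at the acetal carbon) of 5-O-[3,4,5-tris(benzyloxy)benzoyl]-(−)-quinic acid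
Conditions: 16 (1.05 equiv), pyridine, CH2Cl2, −40 → 0 °C
Reagents that add atoms: none
Why: Pyridine-mediated acylation of an alcohol by an aroyl chloride at low temperature; one equivalent should go to the C5 hydroxyl, the only equatorial hydroxyl with a methylene neighbour, while the axial C3 hydroxyl and the doubly flanked C4 hydroxyl lag, and because the C1 oxygen is inside the acylal and any 3-O or 4-O isomer converges on 19 in steps 10 and 11, neither regiochemistry nor stereochemistry is at risk.

Step 10
Reactants: 17 pivalaldehyde acetal of 5-O-[3,4,5-tris(benzyloxy)benzoyl]-(−)-quinic acid; 16 3,4,5-tris(benzyloxy)benzoyl chloride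
Product: 18 pivalaldehyde acetal (R at the acetal carbon) of 3,5-bis-O-[3,4,5-tris(benzyloxy)benzoyl]-(−)-quinic acid
Conditions: 16 (1.1 equiv), pyridine, DMAP (0.1 equiv), CH2Cl2, 0 °C → rt
Reagents that add atoms: none
Why: DMAP-catalysed acylation; the second aroyl group should enter at the axial C3 hydroxyl, which has a methylene neighbour, in preference to the C4 hydroxyl lying between two oxygenated carbons, the 3,5-pattern expected from double silylation of quinate esters, and an isomeric diester would still converge on 19.

Step 11
Reactants: 18 pivalaldehyde acetal of 3,5-bis-O-[3,4,5-tris(benzyloxy)benzoyl]-(−)-quinic acid; 16 3,4,5-tris(benzyloxy)benzoyl chloride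
Product: 19 pivalaldehyde acetal (R at the acetal carbon) of 3,4,5-tris-O-[3,4,5-tris(benzyloxy)benzoyl]-(−)-quinic acid
Conditions: 16 (1.5 equiv), pyridine, DMAP (0.5 equiv), CH2Cl2, 40 °C
Reagents that add atoms: none
Why: DMAP-catalysed acylation under forcing conditions for the hindered equatorial C4 hydroxyl flanked by two aroyloxy groups; base-induced migration of a neighbouring aroyl group onto this oxygen would only change which hydroxyl is acylated last, so the triester is the single end point and no stereocentre is affected.

Step 12
Reactants: 19 pivalaldehyde acetal of 3,4,5-tris-O-[3,4,5-tris(benzyloxy)benzoyl]-(−)-quinic acid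
Product: 20 3,4,5-tris-O-[3,4,5-tris(benzyloxy)benzoyl]-(−)-quinic acid
Conditions: 2 M aq. HCl, THF, 50 °C
Reagents that add atoms: water, O
Why: Acid-catalysed hydrolysis of the dioxolanone acylal, which should be more labile than aryl esters of hindered secondary alcohols and than aryl benzyl ethers in dilute aqueous acid; one water is consumed, its oxygen ending in the carboxyl group or in the pivalaldehyde according to the bond cleaved, and C1 keeps its configuration because no bond to it is broken.

Step 13
Reactants: 20 3,4,5-tris-O-[3,4,5-tris(benzyloxy)benzoyl]-(−)-quinic acid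
Product: 21 3,4,5-tri-O-galloyl-(−)-quinic acid, (1S,3R,4S,5R)-1-hydroxy-3,4,5-tris(3,4,5-trihydroxybenzoyloxy)cyclohexane-1-carboxylic acid
Conditions: H2 (1 atm), Pd/C (10 %), THF/MeOH, rt
Reagents that add atoms: none
Why: Hydrogenolysis of nine aryl benzyl ethers on Pd/C; esters, the tertiary alcohol and the acid are untouched, toluene is the only by-product, and the polyphenol is obtained after filtration without chromatography of base-sensitive esters.

## Compound list

1 | (R)-malic acid | O[C@H](CC(=O)O)C(=O)O | starting material
2 | pivalaldehyde (2,2-dimethylpropanal) | CC(C)(C)C=O | starting material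
3 | 2-[(2R,4R)-2-tert-butyl-5-oxo-1,3-dioxolan-4-yl]acetic acid (tert-butyl and carboxymethyl cis) | CC(C)(C)[C@@H]1O[C@H](CC(=O)O)C(=O)O1 | intermediate
4 | allyl bromide (3-bromoprop-1-ene) | C=CCBr | starting material
5 | dilithium enolate carboxylate of 3 (not isolated) | [Li+].[Li+].CC(C)(C)[C@@H]1OC(CC(=O)[O-])=C([O-])O1 | intermediate
6 | 2-[(2R,4R)-2-tert-butyl-5-oxo-4-(prop-2-en-1-yl)-1,3-dioxolan-4-yl]acetic acid (allyl trans to tert-butyl) | CC(C)(C)[C@@H]1O[C@](CC=C)(CC(=O)O)C(=O)O1 | intermediate
7 | 2-[(2R,4R)-2-tert-butyl-5-oxo-4-(prop-2-en-1-yl)-1,3-dioxolan-4-yl]acetyl chloride (not isolated) | CC(C)(C)[C@@H]1O[C@](CC=C)(CC(=O)Cl)C(=O)O1 | intermediate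
8 | (2R,5R)-2-tert-butyl-5-(3-diazo-2-oxopropyl)-5-(prop-2-en-1-yl)-1,3-dioxolan-4-one | CC(C)(C)[C@@H]1O[C@](CC=C)(CC(=O)C=[N+]=[N-])C(=O)O1 | intermediate
9 | 3-[(2R,4R)-2-tert-butyl-5-oxo-4-(prop-2-en-1-yl)-1,3-dioxolan-4-yl]-2-oxopropyl trifluoroacetate (not isolated) | CC(C)(C)[C@@H]1O[C@](CC=C)(CC(=O)COC(=O)C(F)(F)F)C(=O)O1 | intermediate
10 | (2R,5R)-2-tert-butyl-5-(3-hydroxy-2-oxopropyl)-5-(prop-2-en-1-yl)-1,3-dioxolan-4-one | CC(C)(C)[C@@H]1O[C@](CC=C)(CC(=O)CO)C(=O)O1 | intermediate
11 | (2R,5R)-2-tert-butyl-5-(3-hydroxy-2-oxopropyl)-5-(1,2,4-trioxolan-3-ylmethyl)-1,3-dioxolan-4-one (ozonide, both epimers at the trioxolane carbon, not isolated) | CC(C)(C)[C@@H]1O[C@](CC2OCOO2)(CC(=O)CO)C(=O)O1 | intermediate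
12 | (2R,5R)-2-tert-butyl-5-(3-hydroxy-2-oxopropyl)-5-(2-oxoethyl)-1,3-dioxolan-4-one | CC(C)(C)[C@@H]1O[C@](CC=O)(CC(=O)CO)C(=O)O1 | intermediate
13 | (2R,5R,8S,9R)-2-tert-butyl-8,9-dihydroxy-1,3-dioxaspiro[4.5]decane-4,7-dione (pivalaldehyde acetal of 3-dehydroquinic acid; 8-OH cis to O1, 9-OH trans to 8-OH) | CC(C)(C)[C@@H]1O[C@]2(CC(=O)[C@@H](O)[C@H](O)C2)C(=O)O1 | intermediate
14 | (2R)-2-tert-butyl-7,8,9-trihydroxy-1,3-dioxaspiro[4.5]decan-4-one with the (1S,3R,4S,5R) configuration of (−)-quinic acid (7R,9R; 7-OH and 8-OH cis to O1, 9-OH trans) | CC(C)(C)[C@@H]1O[C@]2(C[C@@H](O)[C@@H](O)[C@H](O)C2)C(=O)O1 | intermediate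
15 | 3,4,5-tris(benzyloxy)benzoic acid | OC(=O)c1cc(OCc2ccccc2)c(OCc2ccccc2)c(OCc2ccccc2)c1 | starting material
16 | 3,4,5-tris(benzyloxy)benzoyl chloride | ClC(=O)c1cc(OCc2ccccc2)c(OCc2ccccc2)c(OCc2ccccc2)c1 | intermediate
17 | pivalaldehyde acetal (R at the acetal carbon, across 1-OH and CO2H) of 5-O-[3,4,5-tris(benzyloxy)benzoyl]-(−)-quinic acid (free 3-OH and 4-OH) | CC(C)(C)[C@@H]1O[C@]2(C[C@@H](O)[C@@H](O)[C@H](OC(=O)c3cc(OCc4ccccc4)c(OCc4ccccc4)c(OCc4ccccc4)c3)C2)C(=O)O1 | intermediate
18 | pivalaldehyde acetal (R at the acetal carbon, across 1-OH and CO2H) of 3,5-bis-O-[3,4,5-tris(benzyloxy)benzoyl]-(−)-quinic acid (free 4-OH) | CC(C)(C)[C@@H]1O[C@]2(C[C@@H](OC(=O)c3cc(OCc4ccccc4)c(OCc4ccccc4)c(OCc4ccccc4)c3)[C@@H](O)[C@H](OC(=O)c3cc(OCc4ccccc4)c(OCc4ccccc4)c(OCc4ccccc4)c3)C2)C(=O)O1 | intermediate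
19 | pivalaldehyde acetal (R at the acetal carbon, across 1-OH and CO2H) of 3,4,5-tris-O-[3,4,5-tris(benzyloxy)benzoyl]-(−)-quinic acid | CC(C)(C)[C@@H]1O[C@]2(C[C@@H](OC(=O)c3cc(OCc4ccccc4)c(OCc4ccccc4)c(OCc4ccccc4)c3)[C@@H](OC(=O)c3cc(OCc4ccccc4)c(OCc4ccccc4)c(OCc4ccccc4)c3)[C@H](OC(=O)c3cc(OCc4ccccc4)c(OCc4ccccc4)c(OCc4ccccc4)c3)C2)C(=O)O1 | intermediate
20 | 3,4,5-tris-O-[3,4,5-tris(benzyloxy)benzoyl]-(−)-quinic acid | O[C@@]1(C(=O)O)C[C@@H](OC(=O)c2cc(OCc3ccccc3)c(OCc3ccccc3)c(OCc3ccccc3)c2)[C@@H](OC(=O)c2cc(OCc3ccccc3)c(OCc3ccccc3)c(OCc3ccccc3)c2)[C@H](OC(=O)c2cc(OCc3ccccc3)c(OCc3ccccc3)c(OCc3ccccc3)c2)C1 | intermediate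
21 | 3,4,5-tri-O-galloyl-(−)-quinic acid, (1S,3R,4S,5R)-1-hydroxy-3,4,5-tris(3,4,5-trihydroxybenzoyloxy)cyclohexane-1-carboxylic acid | O[C@@]1(C(=O)O)C[C@@H](OC(=O)c2cc(O)c(O)c(O)c2)[C@@H](OC(=O)c2cc(O)c(O)c(O)c2)[C@H](OC(=O)c2cc(O)c(O)c(O)c2)C1 | target

## Step count and least certain steps

Total step count: 13. Longest linear sequence: 12 steps (steps 1–7 and 9–13, from 1). Step 8 is a one-step branch from 15.

**Step 6 (key step).** Three things are most likely to go wrong:
- insufficient diastereofacial control, because the catalyst-preferred closing chair carries the C1 acyl carbon axial, so catalyst and substrate preferences are not aligned;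
- loss of the C1 oxygen by β-elimination through the C2 enamine or the enamine of the aldehyde;
- acyl transfer from the dioxolanone to the new C5 hydroxyl, which lies beside the lactone carbonyl in the closing chair.

The fallback closes the same C4–C5 bond by metathesis and adds the oxygens afterwards. It sets out from acid 6, converted as in step 3 into its chloride 7. Stille acylation of 7 with tributyl(vinyl)stannane under zerovalent palladium catalysis, Pd(PPh3)4, should give (2R,5R)-2-tert-butyl-5-(2-oxobut-3-en-1-yl)-5-(prop-2-en-1-yl)-1,3-dioxolan-4-one F1. Ring-closing metathesis with the second-generation Grubbs catalyst, RuCl2(=CHPh)(PCy3)(H2IMes), should give the spiro cyclohexenone (2R,5R)-2-tert-butyl-1,3-dioxaspiro[4.5]dec-8-ene-4,7-dione F2. Weitz–Scheffer epoxidation with H2O2 under control of a 9-amino-9-deoxy-epi-cinchona alkaloid salt, the pseudoenantiomer chosen to place the oxygen cis to the ring oxygen at C1, should give the 8,9-epoxy-1,3-dioxaspiro[4.5]decane-4,7-dione F3. Acid-catalysed opening by water at C5, the carbon remote from the carbonyl, with inversion (Fürst–Plattner rule) comes back to the route at 13.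

**Step 7.** The likely failure is hydride delivery that is not governed by the C5 hydroxyl. Boron bound to the C4 hydroxyl, or undirected axial attack, would give the C3 epimer. Borate complexation of the new cis-3,4-diol may also hinder isolation.

The fallback replaces directed delivery by steric control after the diol is esterified. It sets out from 13. Acylation of both hydroxyls with 16 (pyridine, DMAP cat.) should give the 8,9-bis-O-[3,4,5-tris(benzyloxy)benzoyl] ketone F4. LiBH(sec-Bu)3 in THF at −78 °C should attack the C3 carbonyl from the equatorial direction, since the axial ring oxygen at C1 blocks the axial path, giving the axial 7-hydroxy bis-ester F5. Any ester migration to the C3 oxygen is harmless. Acylation with 16 comes back to the route at 19.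

**Step 12.** The likely failure is slow opening of the hindered acylal relative to acid cleavage of an aryl ester or a benzyl ether, so that an ester or protecting group is lost before the acetal goes.

The fallback removes the acetal before any gallate is present. It sets out from 14. LiOH in aqueous THF should give (−)-quinic acid F6. Benzyl bromide and Cs2CO3 in DMF should give benzyl (−)-quinate F7. Acylation with 16 (DMAP, pyridine) should esterify the three secondary hydroxyls, the tertiary one being too hindered, to give benzyl 3,4,5-tris-O-[3,4,5-tris(benzyloxy)benzoyl]quinate F8. Hydrogenolysis over Pd/C removes ten benzyl groups and comes back to the route at 21.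

## Further compounds

F1 | step 6 | (2R,5R)-2-tert-butyl-5-(2-oxobut-3-en-1-yl)-5-(prop-2-en-1-yl)-1,3-dioxolan-4-one | CC(C)(C)[C@@H]1O[C@](CC=C)(CC(=O)C=C)C(=O)O1
F2 | step 6 | (2R,5R)-2-tert-butyl-1,3-dioxaspiro[4.5]dec-8-ene-4,7-dione | CC(C)(C)[C@@H]1O[C@]2(CC(=O)C=CC2)C(=O)O1
F3 | step 6 | (2R,5R)-2-tert-butyl-8,9-epoxy-1,3-dioxaspiro[4.5]decane-4,7-dione, epoxide oxygen cis to O1 | CC(C)(C)[C@@H]1O[C@]2(CC(=O)[C@H]3O[C@H]3C2)C(=O)O1
F4 | step 7 | 8,9-bis-O-[3,4,5-tris(benzyloxy)benzoyl] derivative of 13 | CC(C)(C)[C@@H]1O[C@]2(CC(=O)[C@@H](OC(=O)c3cc(OCc4ccccc4)c(OCc4ccccc4)c(OCc4ccccc4)c3)[C@H](OC(=O)c3cc(OCc4ccccc4)c(OCc4ccccc4)c(OCc4ccccc4)c3)C2)C(=O)O1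
F5 | step 7 | 8,9-bis-O-[3,4,5-tris(benzyloxy)benzoyl] derivative of 14 (free axial 7-OH) | CC(C)(C)[C@@H]1O[C@]2(C[C@@H](O)[C@@H](OC(=O)c3cc(OCc4ccccc4)c(OCc4ccccc4)c(OCc4ccccc4)c3)[C@H](OC(=O)c3cc(OCc4ccccc4)c(OCc4ccccc4)c(OCc4ccccc4)c3)C2)C(=O)O1
F6 | step 12 | (−)-quinic acid | O[C@@]1(C(=O)O)C[C@@H](O)[C@@H](O)[C@H](O)C1
F7 | step 12 | benzyl (−)-quinate | O[C@@]1(C(=O)OCc2ccccc2)C[C@@H](O)[C@@H](O)[C@H](O)C1
F8 | step 12 | benzyl 3,4,5-tris-O-[3,4,5-tris(benzyloxy)benzoyl]-(−)-quinate | O[C@@]1(C(=O)OCc2ccccc2)C[C@@H](OC(=O)c2cc(OCc3ccccc3)c(OCc3ccccc3)c(OCc3ccccc3)c2)[C@@H](OC(=O)c2cc(OCc3ccccc3)c(OCc3ccccc3)c(OCc3ccccc3)c2)[C@H](OC(=O)c2cc(OCc3ccccc3)c(OCc3ccccc3)c(OCc3ccccc3)c2)C1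
A1 | alternative 1 | 3-(benzyloxy)-5-(tert-butyldimethylsilyloxy)-6-ethenyloxan-2-one, silyloxy and ethenyl cis | O=C1C(OCc2ccccc2)C[C@@H](O[Si](C)(C)C(C)(C)C)[C@@H](C=C)O1
A2 | alternative 1 | 1-benzyloxy-3-(tert-butyldimethylsilyloxy)cyclohex-4-ene-1-carboxylic acid, benzyloxy and silyloxy cis | OC(=O)[C@]1(OCc2ccccc2)C[C@@H](O[Si](C)(C)C(C)(C)C)C=CC1
A3 | alternative 2 | (2S,4S)-1,5-diiodo-2,3,4-tris(methoxymethoxy)pentane | IC[C@@H](OCOC)C(OCOC)[C@H](OCOC)CI
A4 | alternative 2 | 1,3-dithiane | C1CSCSC1
A5 | alternative 2 | 8,9,10-tris(methoxymethoxy)-1,5-dithiaspiro[5.5]undecane (8,10-trans) | S1CCCSC12C[C@@H](OCOC)C(OCOC)[C@H](OCOC)C2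
A6 | alternative 3 | benzyl 3-(5-formyl-2,2-dimethyl-1,3-dioxolan-4-yl)-2-oxopropanoate, ring substituents cis | O=C(C(=O)OCc1ccccc1)C[C@H]1OC(C)(C)O[C@H]1C=O
A7 | alternative 3 | nitromethane | C[N+](=O)[O-]
A8 | alternative 3 | benzyl 6-nitro-3,4-O-isopropylidenequinate | O[C@@]1(C(=O)OCc2ccccc2)C[C@H]2OC(C)(C)O[C@H]2[C@H](O)[C@H]1[N+](=O)[O-]
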